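At 10.0 min into the zeta run, substrate reads 27.1 % and target 72.9 %, together 100 % of the substrate charged, so at a scatter of 0.3 percentage points this zeta reading shows nothing held in between.

in all of them: substrate 1.4 M

| charge | reagent | initiator | remark | time |
|---|---|---|---|---|
| zeta | 1.5 equiv | 1.1 mol% | the very flask that is asked about, followed so far |  |
| gamma | 1.5 equiv | 1.7 mol% | run made earlier |  |
| flask | 1.50 equiv | 1.1 mol% |  | 4.0 h |

zeta run (percent of the substrate charged)

| time / min | substrate / % | target / % |
|---|---|---|
| 10.0 | 27.1 | 72.9 |
| 20.0 | 7.1 | 92.3 |
| 50.0 | 0.1 | 100.0 |
| 120 | 0 | 99.8 |

gamma run (percent of the substrate charged)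

| time / h | substrate / % | target / % |
|---|---|---|
| 0.333 | 3.9 | 95.9 |
| 1.00 | 0.2 | 99.5 |
| 2.00 | 0.1 | 99.7 |
| 3.00 | 0 | 99.6 |

(scatter of a reading: 0.3 percentage points)

- the reaction counts as stopped when no species that holds the substrate changes by six tenths of a point or more over the second half of the time

- which holds at 4.0 h: what has brought the reaction to rest, or that it has not come to rest (it is still moving / the reagent has run out first / all of the substrate has reacted / forward and back rates have come level)
- share of the substrate used up at 4.0 h
- target at 4.0 h, in percent of the substrate charged

Book that passage from substrate to target as a single entry, and reckon one reagent per target. The flask has the zeta recipe, so its ledger can be opened from zeta. Substrate is the limiting reagent, because you charge 1.50 equiv, more than one equivalent. First entry: substrate still unreacted, 0 % at 120 min in zeta. Second entry: target, 99.8 % at that time. Those two close the books within the scatter. Third entry, on the other side: by my reckoning the reagent keeps 33.3 % of its own charge unused.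

The target ceiling stands here at 100 %: the smaller of the reagent equivalents and one, read as a share of the substrate charged. Mine is a bound, not a yield.

The forecast says: all of the substrate has reacted, with conversion 100 % (range 99.7 % to 100 %) and target 99.7 % (range 99.2 % to 100 %). On the reagent it writes “so it cannot have run out”.

At 4.0 h the flask gives: all of the substrate has reacted, with conversion 100 % and target 99.8 %.

    reagent + first chain carrier → target + second chain carrier (k = 5.70 × 10⁵ /M/min)
    substrate + initiating radical → capped initiator + first chain carrier (k = 1.20 × 10⁵ /M/s)
    initiator → 2 initiating radical (k = 0.00790 /min)
    substrate + second chain carrier → by-product + first chain carrier (k = 12000 /M/s)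
    2 second chain carrier → ended chains (k = 6.00 × 10⁷ /M/s)
    substrate → decomposition product (k = 2.10 × 10⁻⁴ /min)

In the flask, reagent stands at 33 % of its charge, and target sits under the ceiling of 100 %. Now take the neighbour with 0.380 equiv of reagent, other charges held. The same rule gives a ceiling of 38.0 %, and the short side of the ledger changes, since that charge is less than one equivalent. At 4.00 h the neighbour gives target 38.0 %, with reagent at 0 % of its charge and substrate still at 57.2 %.

The readings were computed for an exercise, and the scatter is random.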